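**Plan**

1. Retrosynthesis: take off the phenol and aldehyde protection, make C8=CH2 from a C8 ketone, make C3–Br from a C3 radical (hence from a C3–N bond), then cut the C3–C4 bond of ring A.
2. The freed gem-dimethyl carbon C4 is reconnected to C7. In the target C4 is 1,3 to C7 across C5–C6, and C8, next to C7, is sp2. Ring B (C5–C10) with a C8 carbonyl is therefore the six-membered ring of a nopinone, and C4–C5–C6–C7 is its cyclobutane.
3. C9–C11 (aryl addition to a C9 methylidene ketone), C10–CH3 (cuprate), C10–C1 (Grignard addition with oxidative 1,3-transposition) and the C3 oxime ether are cut next. This leads to (+)-nopinone (1) and a protected bromo-hydroquinone aldehyde.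
4. Forward: the pinane bicycle is decorated at C10 and C9. One operation then opens the cyclobutane from the C8 ketyl and closes ring A (C3–C4) by 6-exo attack of the C4 radical on the oxime carbon C3. N–O cleavage, deaminative bromination, methylenation and deprotection follow.
5. Stereochemistry: all from (1R,5S)-nopinone. The gem-dimethyl bridge (the future C4) sends the C10 methyl group and the C9 hydrogen to the opposite face, so C1, C11 and C4 end up cis (cis ring fusion, 9α-arylmethyl). C3–Br comes from equatorial bromine transfer to the C3 radical.

Key step: step 11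

Remarks: C1–C12 are the drimane locants of the target (ring A: C1–C5 and C10; ring B: C5–C10; C11 benzylic carbon; C12 methylidene carbon). β is the face of the C10 methyl group; syn and anti refer to the gem-dimethyl bridge of the bicyclo[3.1.1]heptanes. C3 of 14 and 15 is drawn as the expected equatorial epimer, which is of no consequence because C3 is planar again in step 13; oxime ethers are drawn E.

Step 1
Reactants: 1 (+)-nopinone
Product: 2 apoverbenone
Conditions: LiN(iPr)2, THF, −78 °C; PhS(Cl)=N-t-Bu, −78 °C
Reagents that add atoms: none
Why: Deprotonation can occur only at the α-methylene group (the bridgehead cannot enolize), and the sulfinimidoyl chloride dehydrogenates the lithium enolate to the enone in the same flask (ketone dehydrogenation by sulfinimidoylation and elimination); no stereocenter is touched.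

Step 2
Reactants: 2 apoverbenone
Product: 3 tertiary allylic alcohol (butenyl anti to the bridge)
Conditions: CH2=CHCH2CH2MgBr, THF, −78 → 0 °C; aq. NH4Cl
Reagents that add atoms: but-3-enylmagnesium bromide, C=CCC[Mg]Br
Why: Grignard 1,2-addition to the enone carbonyl from the face anti to the gem-dimethyl bridge brings in C1–C3 and one extra carbon; the carbinol configuration is erased in step 3.

Step 3
Reactants: 3 tertiary allylic alcohol
Product: 4 butenyl enone
Conditions: [C5H5NH][CrO3Cl] (pyridinium chlorochromate), 4 Å sieves, CH2Cl2, rt
Reagents that add atoms: pyridinium chlorochromate, [O-][Cr](=O)(=O)Cl.c1cc[nH+]cc1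
Why: Babler–Dauben oxidative transposition: the chromate ester of the tertiary allylic alcohol undergoes a [3,3]-shift and is oxidized, which puts the carbonyl on the carbon that becomes C8 and leaves the chain on the future C10 of a β-substituted enone.

Step 4
Reactants: 4 butenyl enone
Product: 5 methyl butenyl ketone
Conditions: Me2CuLi (from MeLi and CuI), Et2O, −20 → 0 °C; aq. NH4Cl
Reagents that add atoms: lithium dimethylcuprate, [Li+].C[Cu-]C
Why: Cuprate conjugate addition occurs on the face anti to the gem-dimethyl bridge, as it does with verbenone, and so sets the quaternary C10 center with methyl anti and the chain syn to the bridge (the relationship needed for the cis ring fusion).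

Step 5
Reactants: 5 methyl butenyl ketone
Product: 7 keto oxime ether (O-benzyl oxime), via keto aldehyde 6 (not isolated)
Conditions: O3, CH2Cl2/MeOH, −78 °C; Me2S; then BnONH2, pyridine, 0 °C → rt
Reagents that add atoms: O-benzylhydroxylamine, NOCc1ccccc1
Why: Ozonolysis with reductive work-up cleaves the only alkene to the C3 aldehyde, which condenses with O-benzylhydroxylamine far faster than the hindered ketone (the oxygen brought in by ozone leaves again as water); no stereocenter is affected.

Step 6
Reactants: 7 keto oxime ether
Product: 8 methylidene ketone
Conditions: (CH2O)n, [PhNH2Me][CF3CO2], THF, reflux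
Reagents that add atoms: formaldehyde (as paraformaldehyde), C=O
Why: Mannich-type α-methylenation (iminium ion from formaldehyde and the anilinium salt, then β-elimination) can take place only at C9, the single enolizable position, and installs C11.

Step 7
Reactants: 9 2,5-dibromohydroquinone
Product: 10 bis-MOM dibromide
Conditions: MOMCl, i-Pr2NEt, CH2Cl2, 0 °C → rt
Reagents that add atoms: chloromethyl methyl ether, COCCl
Why: O-Alkylation of both phenols (MOM ether formation) masks the hydroquinone for the organometallic and reductive steps.

Step 8
Reactants: 10 bis-MOM dibromide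
Product: 11 bromo aldehyde
Conditions: n-BuLi (1 equiv), THF, −78 °C; DMF; aq. NH4Cl
Reagents that add atoms: N,N-dimethylformamide, CN(C)C=O
Why: A single bromine–lithium exchange of the symmetrical dibromide and formylation of the aryllithium with DMF should give the monoaldehyde.

Step 9
Reactants: 11 bromo aldehyde
Product: 12 bromo aryl dioxolane
Conditions: TMSOCH2CH2OTMS, TMSOTf (cat.), CH2Cl2, −78 °C
Reagents that add atoms: 1,2-bis(trimethylsilyloxy)ethane, C[Si](C)(C)OCCO[Si](C)(C)C
Why: Acetalization with the bis-silyl glycol under silyl triflate catalysis is aprotic and leaves the MOM ethers intact.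

Step 10
Reactants: 8 methylidene ketone; 12 bromo aryl dioxolane
Product: 13 arylmethyl ketone (arylmethyl syn to the bridge)
Conditions: 12, n-BuLi, THF, −78 °C; MgBr2·OEt2; CuI (10 mol%); then 8, −78 → −40 °C; aq. NH4Cl at −78 °C
Reagents that add atoms: none
Why: Copper-catalyzed conjugate addition of the aryl Grignard reagent (from bromine–lithium exchange and transmetalation) to the unhindered methylidene carbon C11; C9 is set by kinetic protonation of the magnesium enolate from the face anti to the gem-dimethyl bridge, which leaves the arylmethyl group syn to the bridge.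

Step 11
Reactants: 13 arylmethyl ketone
Product: 14 cis-decalone alkoxyamine
Conditions: SmI2 (2.5 equiv, slow addition), HMPA, THF, −78 → 0 °C; aq. NH4Cl
Reagents that add atoms: none
Why: Proposed new method: SmI2–HMPA reduces the C8 carbonyl to a ketyl whose singly occupied orbital overlaps the strained C7–C4 bond of the cyclobutane, and β-scission (loss of the four-membered ring strain, a tertiary C4 radical instead of the primary C6 radical, a trivalent samarium enolate on the C7 side) sets free the C4 radical, which adds to C3 of the oxime ether before a second SmI2 reduces the alkoxyaminyl radical, and work-up protonates nitrogen and the enolate. The closest known reaction types are the SmI2- or stannane-induced scission of cyclopropyl and cyclobutyl ketones with tandem radical cyclization and the radical cyclization onto O-benzyl oxime ethers; their union on a pinane ketone is not known. Ring A closes in the 6-exo-trig mode through a chair-like transition state, and the cis ring fusion is inherited, because C4 on C5 and the C1–C3 chain on C10 both stand on the bridge face of 13. The new C3 center should carry nitrogen equatorially (C=N pseudo-equatorial in the chair), but this has no consequence because C3 is a radical again in step 13. The step needs scission to outrun ketyl–oxime coupling, which is secured because that coupling would have to build a second bridge on the hindered face of the pinane, and cyclization to outrun reduction of the tertiary radical, which is secured by slow addition of SmI2 and the high rate of alkyl radical addition to oxime ethers. C9 keeps its configuration since the enolate forms only toward C7.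

Step 12
Reactants: 14 cis-decalone alkoxyamine
Product: 15 cis-decalone amine
Conditions: Mo(CO)6, MeCN/H2O, 80 °C
Reagents that add atoms: none
Why: Reductive N–O cleavage by zerovalent molybdenum under neutral conditions spares the ketone, the MOM ethers and the benzylic dioxolane, which would not survive hydrogenolysis.

Step 13
Reactants: 15 cis-decalone amine
Product: 16 bromo ketone
Conditions: ArC(O)N(OBn)OPiv (Ar = 4-CF3C6H4), BrCCl3, MeCN, 45 °C
Reagents that add atoms: bromotrichloromethane, BrC(Cl)(Cl)Cl
Why: Deaminative bromination: N-amination of the primary amine by the anomeric amide gives an isodiazene that tautomerizes to the monoalkyl diazene, whose radical chain with BrCCl3 passes through the C3 radical; bromine should be delivered to the equatorial β-face because the α-axial approach is blocked by the syn-axial C6 methylene of the cis-decalin, so both C3 epimers of 15 converge on the 3β-bromide.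

Step 14
Reactants: 16 bromo ketone
Product: 17 protected target
Conditions: Cp2TiMe2, toluene/THF, 65 °C, dark
Reagents that add atoms: dimethyltitanocene, C[Ti](C)(C1C=CC=C1)C1C=CC=C1
Why: Petasis methylenation through Cp2Ti=CH2 converts the hindered C8 ketone into the exocyclic alkene without base, so C9 should not epimerize and the secondary bromide should not eliminate.

Step 15
Reactants: 17 protected target
Product: 18 target
Conditions: 2 M aq. HCl, THF, rt
Reagents that add atoms: water, O
Why: Acetal hydrolysis in dilute aqueous acid removes the two aryl MOM ethers and the dioxolane in one operation, conditions that the 1,1-disubstituted alkene and the neopentylic bromide should tolerate at ambient temperature.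

**Compound list**

1 | (+)-nopinone, (1R,5S)-6,6-dimethylbicyclo[3.1.1]heptan-2-one | CC1(C)[C@H]2CCC(=O)[C@@H]1C2 | starting material
2 | apoverbenone, (1R,5R)-6,6-dimethylbicyclo[3.1.1]hept-3-en-2-one | CC1(C)[C@H]2C=CC(=O)[C@@H]1C2 | intermediate
3 | (1R,2R,5R)-2-(but-3-en-1-yl)-6,6-dimethylbicyclo[3.1.1]hept-3-en-2-ol (butenyl anti, hydroxyl syn to the gem-dimethyl bridge) | CC1(C)[C@H]2C=C[C@](O)(CCC=C)[C@@H]1C2 | intermediate
4 | (1S,5R)-4-(but-3-en-1-yl)-6,6-dimethylbicyclo[3.1.1]hept-3-en-2-one (butenyl homologue of (−)-verbenone) | CC1(C)[C@H]2C(=O)C=C(CCC=C)[C@@H]1C2 | intermediate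
5 | (1S,4R,5S)-4-(but-3-en-1-yl)-4,6,6-trimethylbicyclo[3.1.1]heptan-2-one (4-methyl anti, butenyl syn to the gem-dimethyl bridge) | O=C1[C@H]2C[C@H](C2(C)C)[C@](C)(CCC=C)C1 | intermediate
6 | 3-(2,6,6-trimethyl-4-oxobicyclo[3.1.1]hept-2-yl)propanal, ring configuration as in 5 (2-methyl anti, propanal chain syn to the bridge) | O=C1[C@H]2C[C@H](C2(C)C)[C@](C)(CCC=O)C1 | intermediate (not isolated)
7 | O-benzyl oxime of 6 (E shown) | O=C1[C@H]2C[C@H](C2(C)C)[C@](C)(CC/C=N/OCc2ccccc2)C1 | intermediate
8 | O-benzyl oxime of 3-(2,6,6-trimethyl-3-methylidene-4-oxobicyclo[3.1.1]hept-2-yl)propanal, ring configuration as in 5 | O=C1[C@H]2C[C@H](C2(C)C)[C@](C)(CC/C=N/OCc2ccccc2)C1=C | intermediate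
9 | 2,5-dibromobenzene-1,4-diol (2,5-dibromohydroquinone) | Oc1cc(Br)c(O)cc1Br | starting material
10 | 1,4-dibromo-2,5-bis(methoxymethoxy)benzene | COCOc1cc(Br)c(OCOC)cc1Br | intermediate
11 | 4-bromo-2,5-bis(methoxymethoxy)benzaldehyde | COCOc1cc(Br)c(OCOC)cc1C=O | intermediate
12 | 2-[4-bromo-2,5-bis(methoxymethoxy)phenyl]-1,3-dioxolane | COCOc1cc(Br)c(OCOC)cc1C1OCCO1 | intermediate
13 | O-benzyl oxime of 3-[3-{[4-(1,3-dioxolan-2-yl)-2,5-bis(methoxymethoxy)phenyl]methyl}-2,6,6-trimethyl-4-oxobicyclo[3.1.1]hept-2-yl]propanal; arylmethyl group and oxime chain syn, 2-methyl anti to the gem-dimethyl bridge | O=C1[C@H]2C[C@H](C2(C)C)[C@](C)(CC/C=N/OCc2ccccc2)[C@@H]1Cc1cc(OCOC)c(C3OCCO3)cc1OCOC | intermediate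
14 | cis-fused decalone (drimane locants): 3β-(benzyloxyamino)-9α-{[4-(1,3-dioxolan-2-yl)-2,5-bis(methoxymethoxy)phenyl]methyl}-4,4,10β-trimethyl-5β-H-decalin-8-one | O=C1CC[C@@H]2C(C)(C)[C@@H](NOCc3ccccc3)CC[C@]2(C)[C@@H]1Cc1cc(OCOC)c(C3OCCO3)cc1OCOC | intermediate
15 | 3β-amino analogue of 14 (primary amine; 9α-arylmethyl, 5β-H, 10β-methyl, C8 ketone) | O=C1CC[C@@H]2C(C)(C)[C@@H](N)CC[C@]2(C)[C@@H]1Cc1cc(OCOC)c(C3OCCO3)cc1OCOC | intermediate
16 | 3β-bromo-9α-{[4-(1,3-dioxolan-2-yl)-2,5-bis(methoxymethoxy)phenyl]methyl}-4,4,10β-trimethyl-5β-H-decalin-8-one | O=C1CC[C@@H]2C(C)(C)[C@@H](Br)CC[C@]2(C)[C@@H]1Cc1cc(OCOC)c(C3OCCO3)cc1OCOC | intermediate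
17 | 8-methylidene analogue of 16 | C=C1CC[C@@H]2C(C)(C)[C@@H](Br)CC[C@]2(C)[C@@H]1Cc1cc(OCOC)c(C3OCCO3)cc1OCOC | intermediate
18 | 4-{[3β-bromo-4,4,10β-trimethyl-8-methylidene-5β-H-cis-decalin-9α-yl]methyl}-2,5-dihydroxybenzaldehyde | C=C1CC[C@@H]2C(C)(C)[C@@H](Br)CC[C@]2(C)[C@@H]1Cc1cc(O)c(C=O)cc1O | target

**Step count**

Total: 15 steps. Longest linear sequence: 12 steps (steps 1–6 and 10–15); steps 7–9 build the aryl bromide.

**Steps most likely to fail**

Step 11 (Proposed new method). The ketyl may be protonated or reduced further before the cyclobutane opens. The tertiary C4 radical may be reduced by SmI2, or may abstract the benzylic hydrogen at C11, before it reaches C3. Fallback, setting out from 13 and coming back at 14, with known chemistry: a tin hydride radical chain in place of electron transfer (Bu3SnH by syringe pump, AIBN, benzene, 80 °C). Reversible addition of the stannyl radical to the C8 carbonyl oxygen gives the O-stannyl ketyl, which should undergo the same scission and 6-exo cyclization with no reductant present. Hydrogen transfer from the stannane to the alkoxyaminyl radical carries the chain, and hydrolysis of the tin enolate returns 14. Both halves are established stannane chemistry (O-stannyl ketyl scission of strained-ring ketones with tandem cyclization; stannyl radical addition–cyclization of carbonyl compounds onto O-benzyl oximes), though they have not been joined on a cyclobutyl ketone. No new compound is made.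

Step 13. N-Amination of the neopentylic amine may be slow relative to decomposition of the anomeric amide, and bromine transfer to the C3 radical may lose facial selectivity at 45 °C. Fallback, setting out from 15 and coming back at 16: condensation with 2,4,6-triphenylpyrylium tetrafluoroborate (EtOH, reflux) should give the N-alkyl-2,4,6-triphenylpyridinium tetrafluoroborate F1. Single-electron reduction of F1 (Ir(ppy)3 cat., i-Pr2NEt, blue light, MeCN, rt or below) in the presence of BrCCl3 generates the same C3 radical by C–N fragmentation, without an isodiazene and at a lower temperature, where the equatorial preference of the bromine transfer should be sharper. Formation of F1 at this hindered nitrogen may itself be slow.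

Step 10. The enolate may be protonated in part from the bridge face, or the kinetically formed C9 epimer (arylmethyl syn to the bridge) may epimerize during work-up.

Further compounds
F0 | step 11 | none | none
F1 | step 13 | 1-[(drimane locants) 9α-{[4-(1,3-dioxolan-2-yl)-2,5-bis(methoxymethoxy)phenyl]methyl}-4,4,10β-trimethyl-8-oxo-5β-H-decalin-3β-yl]-2,4,6-triphenylpyridinium tetrafluoroborate | O=C1CC[C@@H]2C(C)(C)[C@@H]([n+]3c(-c4ccccc4)cc(-c4ccccc4)cc3-c3ccccc3)CC[C@]2(C)[C@@H]1Cc1cc(OCOC)c(C3OCCO3)cc1OCOC.F[B-](F)(F)F
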